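Kazinol C is divided at the C1'–CH2 bond into a ring B aryl bromide and a ring A propyl iodide. The plan rests on reading the two prenyl groups on the adjacent carbons C2' and C3' of catechol ring B as the remnants of a fused cyclohexene. Ozonolysis of the C6=C7 bond of a 4-bromo-1,2-bis(silyloxy)-5,8-dihydronaphthalene opens that carbocycle in one operation into two CH2CHO arms held on neighbouring ring carbons. A double isopropylidene Wittig reaction then completes both prenyl units. The precursor derives from bought 5,8-dihydro-1-naphthol by para-bromination (future C1') and ortho-hydroxylation (future C5'–OH). Negishi coupling, an aromatic Claisen shift to C5 of ring A and desilylation finish the route.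

Key step: step 5

Remark: ring A is the resorcinol ring (C1 chain, C2 and C4 oxygen, C5 1,1-dimethylallyl) and ring B the catechol ring (C1' chain, C2'/C3' prenyl, C4'/C5' oxygen). TBS = tert-butyldimethylsilyl and prenyl = 3-methylbut-2-enyl. Ozonide 8 is drawn as the monomeric bicycle, on the assumption that any oligomeric peroxide formed beside it is reduced by PPh3 to the same dialdehyde.

Step 1
Reactants: 1 5,8-dihydro-1-naphthol
Product: 2 4-bromo-5,8-dihydronaphthalen-1-ol
Conditions: N-bromosuccinimide (1.0 equiv), MeCN, −20 → 0 °C, dark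
Reagents that add atoms: N-bromosuccinimide, O=C1CCC(=O)N1Br
Why: Electrophilic aromatic bromination: the free phenol makes the para carbon C4 the most nucleophilic site, N-bromosuccinimide in acetonitrile is a para-selective bromine source that builds up neither HBr nor Br2, and cold, dark conditions should leave the isolated C6=C7 bond and the benzylic/allylic CH2 groups untouched.

Step 2
Reactants: 2 4-bromo-5,8-dihydronaphthalen-1-ol
Product: 4 4-bromo-1-hydroxy-5,8-dihydronaphthalene-2-carbaldehyde, via salicyl alcohol 3 (not isolated)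
Conditions: MgCl2 (2 equiv), Et3N (4 equiv), (CH2O)n (6 equiv), THF, reflux; 1 M HCl work-up
Reagents that add atoms: paraformaldehyde (reacts as formaldehyde), C=O
Why: Magnesium-mediated ortho-formylation (Casnati–Skattebøl reaction): the magnesium phenoxide delivers coordinated formaldehyde to the only free ortho carbon C2 and a second formaldehyde takes a hydride from the benzylic alkoxide, conditions under which the aryl bromide and the skipped alkene are inert.

Step 3
Reactants: 4 4-bromo-1-hydroxy-5,8-dihydronaphthalene-2-carbaldehyde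
Product: 6 4-bromo-5,8-dihydronaphthalene-1,2-diol, via aryl formate 5 (not isolated)
Conditions: 30% H2O2 (1.2 equiv), 1 M NaOH (2 equiv), degassed THF/H2O, 0 °C → rt, Ar; then 1 M HCl
Reagents that add atoms: hydrogen peroxide, OO
Why: Dakin oxidation: hydroperoxide adds to the aldehyde, the electron-rich aryl group migrates to oxygen and formate 5 is saponified in the flask, while alkaline H2O2 does not epoxidise an unactivated alkene and exclusion of air with early acidification protects the catecholate.

Step 4
Reactants: 6 4-bromo-5,8-dihydronaphthalene-1,2-diol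
Product: 7 4-bromo-1,2-bis(tert-butyldimethylsilyloxy)-5,8-dihydronaphthalene
Conditions: TBSCl (2.5 equiv), imidazole (5 equiv), DMF, rt
Reagents that add atoms: tert-butyldimethylsilyl chloride, CC(C)(C)[Si](C)(C)Cl
Why: Imidazole-promoted silylation of both phenols gives ethers that shield the arene in the ozonolysis and can later be removed with fluoride, without the acid or hydrogenolysis that prenyl groups would not tolerate.

Step 5
Reactants: 7 4-bromo-1,2-bis(tert-butyldimethylsilyloxy)-5,8-dihydronaphthalene
Product: 9 2,2'-[3-bromo-5,6-bis(tert-butyldimethylsilyloxy)-1,2-phenylene]diacetaldehyde, via bicyclic ozonide 8 (not isolated)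
Conditions: O3/O2, CH2Cl2, Sudan Red 7B (trace), −78 °C, stopped when the dye fades; Ar purge; PPh3 (1.2 equiv), −78 °C → rt; solvent exchanged for THF below 25 °C, used at once
Reagents that add atoms: ozone, [O-][O+]=O
Why: The unconjugated ring alkene C6=C7 takes up ozone in a concerted [3+2] cycloaddition, the 1,2,3-trioxolane splits into an aldehyde and a carbonyl oxide that stay tethered through the arene and recombine to the 1,2,4-trioxolane 8 (Criegee mechanism), and PPh3 abstracts one oxygen to release dialdehyde 9. The closest known case is the ozonolysis of 1,4-dihydronaphthalene to benzene-1,2-diacetaldehyde. No ring is closed in the product: the six-membered carbocycle fused at C4a–C8a is opened, and the trioxolane of 8 is only a transient cycloadduct. No stereocentre is created in 9, since the two bridgehead centres of 8 (cis by necessity of the bicycle) disappear on reduction. The step needs chemoselectivity for the alkene over the oxygenated arene, which is secured by the far higher rate of ozone with an isolated alkene, by the deactivating bromine and the two bulky silyl ethers on the ring, and by the dye end point. Both CH2CHO arms stem from one ring spanning C4a and C8a (future C2' and C3'), so their vicinal placement needs no regiocontrol, and PPh3 is the reductant of choice because Ph3PO is harmless in the next step, so the enolisable dialdehyde can go on unpurified.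

Step 6
Reactants: 9 2,2'-[3-bromo-5,6-bis(tert-butyldimethylsilyloxy)-1,2-phenylene]diacetaldehyde; 10 isopropyltriphenylphosphonium iodide
Product: 12 1-bromo-4,5-bis(tert-butyldimethylsilyloxy)-2,3-diprenylbenzene, via isopropylidene ylide 11 (not isolated)
Conditions: 10 (3.0 equiv), NaN(SiMe3)2 (2.9 equiv), THF, 0 °C; then 9 in THF added at −78 °C, → 0 °C
Reagents that add atoms: isopropyltriphenylphosphonium iodide (10), CC(C)[P+](c1ccccc1)(c1ccccc1)c1ccccc1.[I-]
Why: Twofold Wittig olefination: run cold into an excess of ylide that holds no residual amide base, both aldehydes should be attacked faster than they are deprotonated, the two identical methyl groups on the ylide carbon remove any E/Z question, and NaN(SiMe3)2, unlike an alkyllithium, cannot exchange the aryl bromide.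

Step 7
Reactants: 13 umbelliferone (7-hydroxycoumarin)
Product: 14 7-hydroxychroman-2-one
Conditions: H2 (1 atm), 10% Pd/C, THF, rt
Reagents that add atoms: none
Why: Catalytic hydrogenation saturates only the conjugated C3=C4 bond of the coumarin, and the aprotic solvent prevents alcoholysis of the aryl ester lactone that results.

Step 8
Reactants: 14 7-hydroxychroman-2-one; 15 prenyl bromide
Product: 16 7-(prenyloxy)chroman-2-one
Conditions: 15 (1.2 equiv), K2CO3 (1.5 equiv), dry acetone, rt → 40 °C
Reagents that add atoms: prenyl bromide (15), CC(C)=CCBr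
Why: Williamson etherification: the C7 hydroxyl is the only free phenol because the second ring A oxygen is tied up in the lactone, and anhydrous carbonate in acetone should alkylate it at the primary allylic carbon without opening the lactone.

Step 9
Reactants: 16 7-(prenyloxy)chroman-2-one
Product: 17 2-(3-hydroxypropyl)-5-(prenyloxy)phenol
Conditions: LiAlH4 (1.5 equiv), THF, 0 °C → rt; aq. potassium sodium tartrate (KNaC4H4O6) work-up
Reagents that add atoms: none
Why: Hydride reduction of the lactone releases the C2 phenol and the three-carbon chain as a primary alcohol in one operation, and the allyl aryl ether is not touched by LiAlH4.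

Step 10
Reactants: 17 2-(3-hydroxypropyl)-5-(prenyloxy)phenol
Product: 18 2-(tert-butyldimethylsilyloxy)-1-[3-(tert-butyldimethylsilyloxy)propyl]-4-(prenyloxy)benzene
Conditions: TBSCl (2.4 equiv), imidazole (5 equiv), DMF, rt
Reagents that add atoms: tert-butyldimethylsilyl chloride, CC(C)(C)[Si](C)(C)Cl
Why: Exhaustive silylation avoids having to distinguish phenol from primary alcohol at this point and rules out the chroman closure that direct activation of the alcohol beside a free phenol would invite.

Step 11
Reactants: 18 2-(tert-butyldimethylsilyloxy)-1-[3-(tert-butyldimethylsilyloxy)propyl]-4-(prenyloxy)benzene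
Product: 19 3-[2-(tert-butyldimethylsilyloxy)-4-(prenyloxy)phenyl]propan-1-ol
Conditions: camphorsulfonic acid (10 mol%), MeOH/CH2Cl2 1:1, 0 °C
Reagents that add atoms: none
Why: Acid-catalysed methanolysis cleaves primary alkyl silyl ethers much faster than aryl silyl ethers, whose oxygen is less basic, and catalytic acid at 0 °C should not ionise the prenyl ether.

Step 12
Reactants: 19 3-[2-(tert-butyldimethylsilyloxy)-4-(prenyloxy)phenyl]propan-1-ol
Product: 20 2-(tert-butyldimethylsilyloxy)-1-(3-iodopropyl)-4-(prenyloxy)benzene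
Conditions: PPh3 (1.3 equiv), I2 (1.3 equiv), imidazole (2 equiv), CH2Cl2, 0 °C (reagent premixed), dark
Reagents that add atoms: iodine, II
Why: Appel iodination: the alkoxyphosphonium ion is displaced by iodide in an SN2 step at the unhindered primary carbon, and premixing PPh3 with I2 leaves no free iodine for the prenyl double bond.

Step 13
Reactants: 20 2-(tert-butyldimethylsilyloxy)-1-(3-iodopropyl)-4-(prenyloxy)benzene; 12 1-bromo-4,5-bis(tert-butyldimethylsilyloxy)-2,3-diprenylbenzene
Product: 22 1-[2-(tert-butyldimethylsilyloxy)-4-(prenyloxy)phenyl]-3-[4,5-bis(tert-butyldimethylsilyloxy)-2,3-diprenylphenyl]propane, via alkylzinc iodide 21 (not isolated)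
Conditions: 20 (1.3 equiv), Zn dust (2 equiv, activated with BrCH2CH2Br and Me3SiCl), LiCl (1.5 equiv), THF, 25–40 °C; then 12 (1.0 equiv), Pd(OAc)2 (2 mol%), SPhos (2-dicyclohexylphosphino-2',6'-dimethoxybiphenyl, 4 mol%), THF, 25 → 50 °C
Reagents that add atoms: none
Why: Negishi sp3–sp2 cross-coupling: LiCl-assisted zinc insertion into the primary alkyl iodide tolerates silyl and allyl ethers, the bulky electron-rich biarylphosphine lets zerovalent palladium add to the electron-rich, ortho-substituted bromide and eliminate reductively faster than β-hydride loss, and the trisubstituted prenyl ether is a poor substrate for π-allyl ionisation.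

Step 14
Reactants: 22 1-[2-(tert-butyldimethylsilyloxy)-4-(prenyloxy)phenyl]-3-[4,5-bis(tert-butyldimethylsilyloxy)-2,3-diprenylphenyl]propane
Product: 25 tris-TBS kazinol C (free C4 phenol; 2-methylbut-3-en-2-yl group at C5 of ring A), via ortho-dienone 23 (not isolated), via trimethylsilyl ether 24 (not isolated)
Conditions: N,O-bis(trimethylsilyl)acetamide (3 equiv), PhNEt2, 190 °C, sealed tube, Ar; then citric acid, MeOH/THF, rt
Reagents that add atoms: none
Why: Aromatic Claisen rearrangement: the suprafacial [3,3] shift inverts the prenyl unit and delivers it as a 1,1-dimethylallyl group to C5, the ortho carbon para to the C2 silyloxy donor, because C3 is wedged between two oxygen substituents (one a bulky silyl ether) and the para carbon C1 is blocked by the chain, while silylation of the liberated phenol in the flask shuts off the abnormal Claisen and dihydrobenzofuran pathways before the labile trimethylsilyl group is removed by mild methanolysis.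

Step 15
Reactants: 25 tris-TBS kazinol C
Product: 26 kazinol C
Conditions: Bu4NF (3.6 equiv), AcOH (3.6 equiv), THF, 0 °C, Ar; degassed pH 7 phosphate buffer work-up
Reagents that add atoms: none
Why: Fluoride-driven cleavage of the three aryl silyl ethers, in which the acetic acid buffer protonates each phenoxide as it forms, so that the air-sensitive catecholate does not accumulate and neither strong base nor acid is present to cyclise the C3' prenyl group onto the C4' hydroxyl.

Compound list
1 | 5,8-dihydro-1-naphthol | Oc1cccc2c1CC=CC2 | starting material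
2 | 4-bromo-5,8-dihydronaphthalen-1-ol | Oc1ccc(Br)c2c1CC=CC2 | intermediate
3 | 4-bromo-2-(hydroxymethyl)-5,8-dihydronaphthalen-1-ol (salicyl alcohol, present as magnesium alkoxide, not isolated) | OCc1cc(Br)c2CC=CCc2c1O | intermediate
4 | 4-bromo-1-hydroxy-5,8-dihydronaphthalene-2-carbaldehyde | O=Cc1cc(Br)c2CC=CCc2c1O | intermediate
5 | 4-bromo-1-hydroxy-5,8-dihydronaphthalen-2-yl formate (not isolated) | O=COc1cc(Br)c2CC=CCc2c1O | intermediate
6 | 4-bromo-5,8-dihydronaphthalene-1,2-diol | Oc1cc(Br)c2CC=CCc2c1O | intermediate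
7 | 4-bromo-1,2-bis(tert-butyldimethylsilyloxy)-5,8-dihydronaphthalene | CC(C)(C)[Si](C)(C)Oc1cc(Br)c2CC=CCc2c1O[Si](C)(C)C(C)(C)C | intermediate
8 | C6/C7 ozonide of 7 (benzo-fused trioxabicyclo[4.2.1]nonane, racemic, one enantiomer drawn, not isolated) | CC(C)(C)[Si](C)(C)Oc1cc(Br)c2C[C@@H]3OO[C@@H](O3)Cc2c1O[Si](C)(C)C(C)(C)C | intermediate
9 | 2,2'-[3-bromo-5,6-bis(tert-butyldimethylsilyloxy)-1,2-phenylene]diacetaldehyde | O=CCc1c(Br)cc(O[Si](C)(C)C(C)(C)C)c(O[Si](C)(C)C(C)(C)C)c1CC=O | intermediate
10 | isopropyltriphenylphosphonium iodide | CC(C)[P+](c1ccccc1)(c1ccccc1)c1ccccc1.[I-] | starting material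
11 | isopropylidenetriphenylphosphorane (not isolated) | CC(C)=P(c1ccccc1)(c1ccccc1)c1ccccc1 | intermediate
12 | 1-bromo-4,5-bis(tert-butyldimethylsilyloxy)-2,3-diprenylbenzene | CC(C)=CCc1c(Br)cc(O[Si](C)(C)C(C)(C)C)c(O[Si](C)(C)C(C)(C)C)c1CC=C(C)C | intermediate
13 | umbelliferone (7-hydroxycoumarin) | O=c1ccc2ccc(O)cc2o1 | starting material
14 | 7-hydroxychroman-2-one | O=C1CCc2ccc(O)cc2O1 | intermediate
15 | prenyl bromide (1-bromo-3-methylbut-2-ene) | CC(C)=CCBr | starting material
16 | 7-(prenyloxy)chroman-2-one | CC(C)=CCOc1ccc2CCC(=O)Oc2c1 | intermediate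
17 | 2-(3-hydroxypropyl)-5-(prenyloxy)phenol | CC(C)=CCOc1ccc(CCCO)c(O)c1 | intermediate
18 | 2-(tert-butyldimethylsilyloxy)-1-[3-(tert-butyldimethylsilyloxy)propyl]-4-(prenyloxy)benzene | CC(C)=CCOc1ccc(CCCO[Si](C)(C)C(C)(C)C)c(O[Si](C)(C)C(C)(C)C)c1 | intermediate
19 | 3-[2-(tert-butyldimethylsilyloxy)-4-(prenyloxy)phenyl]propan-1-ol | CC(C)=CCOc1ccc(CCCO)c(O[Si](C)(C)C(C)(C)C)c1 | intermediate
20 | 2-(tert-butyldimethylsilyloxy)-1-(3-iodopropyl)-4-(prenyloxy)benzene | CC(C)=CCOc1ccc(CCCI)c(O[Si](C)(C)C(C)(C)C)c1 | intermediate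
21 | 3-[2-(tert-butyldimethylsilyloxy)-4-(prenyloxy)phenyl]propylzinc iodide (not isolated) | CC(C)=CCOc1ccc(CCC[Zn]I)c(O[Si](C)(C)C(C)(C)C)c1 | intermediate
22 | 1-[2-(tert-butyldimethylsilyloxy)-4-(prenyloxy)phenyl]-3-[4,5-bis(tert-butyldimethylsilyloxy)-2,3-diprenylphenyl]propane | CC(C)=CCOc1ccc(CCCc2cc(O[Si](C)(C)C(C)(C)C)c(O[Si](C)(C)C(C)(C)C)c(CC=C(C)C)c2CC=C(C)C)c(O[Si](C)(C)C(C)(C)C)c1 | intermediate
23 | ring A cyclohexa-2,4-dienone carrying H and 2-methylbut-3-en-2-yl on the sp3 carbon C5 (racemic, not isolated) | C=CC(C)(C)C1C=C(CCCc2cc(O[Si](C)(C)C(C)(C)C)c(O[Si](C)(C)C(C)(C)C)c(CC=C(C)C)c2CC=C(C)C)C(O[Si](C)(C)C(C)(C)C)=CC1=O | intermediate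
24 | C4 trimethylsilyl ether of 25 (not isolated) | C=CC(C)(C)c1cc(CCCc2cc(O[Si](C)(C)C(C)(C)C)c(O[Si](C)(C)C(C)(C)C)c(CC=C(C)C)c2CC=C(C)C)c(O[Si](C)(C)C(C)(C)C)cc1O[Si](C)(C)C | intermediate
25 | tris-TBS kazinol C (TBS on O2, O4' and O5'; free C4 phenol; 2-methylbut-3-en-2-yl at C5) | C=CC(C)(C)c1cc(CCCc2cc(O[Si](C)(C)C(C)(C)C)c(O[Si](C)(C)C(C)(C)C)c(CC=C(C)C)c2CC=C(C)C)c(O[Si](C)(C)C(C)(C)C)cc1O | intermediate
26 | kazinol C | C=CC(C)(C)c1cc(CCCc2cc(O)c(O)c(CC=C(C)C)c2CC=C(C)C)c(O)cc1O | target

Total step count: 15.
Longest linear sequence: 9 steps (steps 1–6 or steps 7–12, followed by steps 13–15).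

Steps most likely to fail

Step 6 (twofold Wittig). The basic ylide may deprotonate the acidic benzylic α-carbons instead of adding to the carbonyl groups. That would open the way to intramolecular aldol closure and to incomplete olefination of the second arm. The fallback inverts the polarity of the olefination, so that the arene carries the ylides and the carbonyl partner is cheap acetone used in excess. Setting out from 9, NaBH4 (MeOH/THF, 0 °C) should give the stable, purifiable 2,2'-[3-bromo-5,6-bis(tert-butyldimethylsilyloxy)-1,2-phenylene]diethanol F1. A double Appel reaction (PPh3, I2, imidazole, CH2Cl2) should give 1-bromo-4,5-bis(tert-butyldimethylsilyloxy)-2,3-bis(2-iodoethyl)benzene F2. PPh3 in refluxing MeCN should give the bis(triphenylphosphonium) diiodide F3. NaN(SiMe3)2 (2 equiv, THF, 0 °C) should convert it into the bis-ylide F4, which is quenched with dry acetone and comes back to the route at 12.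

Step 14 (Claisen rearrangement). Migration to C3, thermal loss of the prenyl group as isoprene, or onward rearrangement before the phenol is capped would all consume the most advanced intermediate. Isomers of this size are also hard to separate. The fallback moves the sigmatropic step to fragment level, ahead of the coupling.
- Setting out from 18, heating with N,O-bis(trimethylsilyl)acetamide in PhNEt2 (190 °C) should lead through the fragment ortho-dienone F5 to the fragment trimethylsilyl ether F6.
- Citric acid in MeOH should free 5-(tert-butyldimethylsilyloxy)-4-[3-(tert-butyldimethylsilyloxy)propyl]-2-(2-methylbut-3-en-2-yl)phenol F7, which is purified at this cheap stage.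
- TBSOTf with 2,6-lutidine should give the tris-TBS ether F8.
- Camphorsulfonic acid in MeOH should give 3-[2,4-bis(tert-butyldimethylsilyloxy)-5-(2-methylbut-3-en-2-yl)phenyl]propan-1-ol F9.
- Appel iodination should give the corresponding 3-iodopropylarene F10, and zinc insertion (Zn, LiCl) should give the alkylzinc iodide F11.
- Negishi coupling with 12 under the conditions of step 13 should give tetrakis-TBS kazinol C F12, and desilylation with Bu4NF/AcOH comes back to the route at 26.

This order also keeps the allyl aryl ether away from the palladium step.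

Step 5 (ozonolysis). Ozone may go on to attack the oxygenated arene once the alkene is consumed, or the carbonyl oxide may oligomerise to peroxides that are reduced sluggishly. The fallback replaces the cycloaddition/fragmentation by a two-stage glycol cleavage. Setting out from 7, catalytic OsO4 with N-methylmorpholine N-oxide (acetone/H2O, 0 °C → rt) should give the stable racemic cis-4-bromo-1,2-bis(tert-butyldimethylsilyloxy)-5,6,7,8-tetrahydronaphthalene-6,7-diol F13. NaIO4 on silica gel in CH2Cl2 should cleave it under neutral conditions, and the sequence comes back to the route at 9, which is passed on to step 6 at once.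

Further compounds
F1 | step 6 | 2,2'-[3-bromo-5,6-bis(tert-butyldimethylsilyloxy)-1,2-phenylene]diethanol | OCCc1c(Br)cc(O[Si](C)(C)C(C)(C)C)c(O[Si](C)(C)C(C)(C)C)c1CCO
F2 | step 6 | 1-bromo-4,5-bis(tert-butyldimethylsilyloxy)-2,3-bis(2-iodoethyl)benzene | ICCc1c(Br)cc(O[Si](C)(C)C(C)(C)C)c(O[Si](C)(C)C(C)(C)C)c1CCI
F3 | step 6 | bis(triphenylphosphonium) diiodide derived from F2 | [I-].[I-].Brc1cc(O[Si](C)(C)C(C)(C)C)c(O[Si](C)(C)C(C)(C)C)c(CC[P+](c2ccccc2)(c2ccccc2)c2ccccc2)c1CC[P+](c1ccccc1)(c1ccccc1)c1ccccc1
F4 | step 6 | bis-ylide derived from F3 | Brc1cc(O[Si](C)(C)C(C)(C)C)c(O[Si](C)(C)C(C)(C)C)c(CC=P(c2ccccc2)(c2ccccc2)c2ccccc2)c1CC=P(c1ccccc1)(c1ccccc1)c1ccccc1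
F5 | step 14 | fragment ortho-dienone (racemic) | C=CC(C)(C)C1C=C(CCCO[Si](C)(C)C(C)(C)C)C(O[Si](C)(C)C(C)(C)C)=CC1=O
F6 | step 14 | fragment trimethylsilyl ether of F7 | C=CC(C)(C)c1cc(CCCO[Si](C)(C)C(C)(C)C)c(O[Si](C)(C)C(C)(C)C)cc1O[Si](C)(C)C
F7 | step 14 | 5-(tert-butyldimethylsilyloxy)-4-[3-(tert-butyldimethylsilyloxy)propyl]-2-(2-methylbut-3-en-2-yl)phenol | C=CC(C)(C)c1cc(CCCO[Si](C)(C)C(C)(C)C)c(O[Si](C)(C)C(C)(C)C)cc1O
F8 | step 14 | tris-TBS ether of the ring A fragment | C=CC(C)(C)c1cc(CCCO[Si](C)(C)C(C)(C)C)c(O[Si](C)(C)C(C)(C)C)cc1O[Si](C)(C)C(C)(C)C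
F9 | step 14 | 3-[2,4-bis(tert-butyldimethylsilyloxy)-5-(2-methylbut-3-en-2-yl)phenyl]propan-1-ol | C=CC(C)(C)c1cc(CCCO)c(O[Si](C)(C)C(C)(C)C)cc1O[Si](C)(C)C(C)(C)C
F10 | step 14 | 2,4-bis(tert-butyldimethylsilyloxy)-1-(3-iodopropyl)-5-(2-methylbut-3-en-2-yl)benzene | C=CC(C)(C)c1cc(CCCI)c(O[Si](C)(C)C(C)(C)C)cc1O[Si](C)(C)C(C)(C)C
F11 | step 14 | alkylzinc iodide derived from F10 | C=CC(C)(C)c1cc(CCC[Zn]I)c(O[Si](C)(C)C(C)(C)C)cc1O[Si](C)(C)C(C)(C)C
F12 | step 14 | tetrakis-TBS kazinol C | C=CC(C)(C)c1cc(CCCc2cc(O[Si](C)(C)C(C)(C)C)c(O[Si](C)(C)C(C)(C)C)c(CC=C(C)C)c2CC=C(C)C)c(O[Si](C)(C)C(C)(C)C)cc1O[Si](C)(C)C(C)(C)C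
F13 | step 5 | cis-4-bromo-1,2-bis(tert-butyldimethylsilyloxy)-5,6,7,8-tetrahydronaphthalene-6,7-diol (racemic, one enantiomer drawn) | CC(C)(C)[Si](C)(C)Oc1cc(Br)c2C[C@@H](O)[C@@H](O)Cc2c1O[Si](C)(C)C(C)(C)C
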